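**Retrosynthetic overview**

1. Target 32 ⇐ angeloylation of the equatorial 9α-OH of diol 30 ⇐ trans-diaxial opening of the 7α,8α-epoxy alcohol 28 at C7 by an isopropenyl cuprate ⇐ allylic alcohol 27 ⇐ enone 26 ⇐ C9 ketone 24.
2. Ring A of 24 ⇐ 1,3-dione 16 (C15 by Stork–Danheiser methylation at C4, C4 set by Li/NH3, C2 by LiBH(s-Bu)3) ⇐ Claisen closure of the C2–C3 bond in keto ester 15.
3. Feature the strategy rests on: C9 of ring B bears oxygen and is bonded to C10, which carries the C1–C2 acetate arm trans to that oxygen. The C9–C10 bond is therefore made by a samarium ketyl–enoate 6-exo closure of ring B, aldehyde enoate 12 → hydroxy ester 13.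
4. 12 ⇐ linear hydroformylation of the allyl group and Horner–Wadsworth–Emmons olefination ⇐ (R)-keto ester 6, whose quaternary C5 comes from auxiliary-controlled allylation of ethyl 2-methyl-3-oxobutanoate.
5. Ring order: ring B first (step 8), ring A second (step 11); C7, C8 and the two ester groups last.

Key step: step 8

Remark on naming: bicyclic compounds are named on the decalin skeleton with eremophilane numbering (ring A: C1, C2, C3, C4, C5, C10; ring B: C5, C6, C7, C8, C9, C10; C14 = methyl on C5, C15 = methyl on C4). β is the face of the C5 methyl, α the opposite face, and "trans-decalin" means 10α-H.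

Assumption: in step 2 the lithiated D-valine tert-butyl ester enamine is taken to be allylated on the face that gives the (R)-keto ester under the toluene/HMPA protocol; because the face depends on the auxiliary and on the lithium ligand, the L-valine ester (or THF in place of HMPA) is the remedy if the sign of rotation shows the other enantiomer.

**Route**

Step 1
Reactants: 1 ethyl 2-methyl-3-oxobutanoate; 2 D-valine tert-butyl ester
Product: 3 ethyl (2Z)-3-{[(2R)-1-tert-butoxy-3-methyl-1-oxobutan-2-yl]amino}-2-methylbut-2-enoate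
Conditions: BF3·OEt2 (cat.), benzene, reflux, Dean–Stark
Reagents that add atoms: none
Why: Acid-catalysed condensation of a primary amine with a β-keto ester (enamine formation) should give the hydrogen-bonded Z-enamino ester and so attach the valine-derived auxiliary.

Step 2
Reactants: 3 enamino ester; 4 allyl bromide
Product: 6 ethyl (2R)-2-acetyl-2-methylpent-4-enoate, via allylated ketimine 5 (not isolated)
Conditions: LiN(i-Pr)2, toluene, −78 °C; HMPA, allyl bromide, −78 → −55 °C; then 1 M HCl, 0 °C → rt
Reagents that add atoms: water (O)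
Why: C-Alkylation of the lithiated chiral enamine (auxiliary-controlled enolate alkylation) should run through a lithium chelate in which the valine isopropyl group screens one face, so that allyl bromide sets the quaternary centre (later C5) as R, and mild acid hydrolysis of the ketimine releases the keto ester and the auxiliary.

Step 3
Reactants: 6 ethyl (2R)-2-acetyl-2-methylpent-4-enoate
Product: 7 ethyl (2R)-2-methyl-2-(2-methyl-1,3-dioxolan-2-yl)pent-4-enoate
Conditions: HOCH2CH2OH, p-toluenesulfonic acid monohydrate (cat.), benzene, reflux, Dean–Stark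
Reagents that add atoms: ethylene glycol (OCCO)
Why: Acid-catalysed ketalisation with azeotropic removal of water masks the methyl ketone, which would otherwise be reduced in step 4 and would pinacol-couple with the aldehyde in step 8; the quaternary centre cannot epimerise.

Step 4
Reactants: 7 ethyl (2R)-2-methyl-2-(2-methyl-1,3-dioxolan-2-yl)pent-4-enoate
Product: 8 (2S)-2-methyl-2-(2-methyl-1,3-dioxolan-2-yl)pent-4-en-1-ol
Conditions: LiAlH4, Et2O, 0 °C → rt; water/NaOH work-up
Reagents that add atoms: none
Why: Hydride reduction of the ester gives the neopentyl primary alcohol, the dioxolane and the terminal alkene being inert to LiAlH4 (the descriptor changes only through priorities).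

Step 5
Reactants: 8 (2S)-2-methyl-2-(2-methyl-1,3-dioxolan-2-yl)pent-4-en-1-ol
Product: 9 (2S)-2-methyl-2-(2-methyl-1,3-dioxolan-2-yl)pent-4-enal
Conditions: Dess–Martin periodinane, pyridine, CH2Cl2, 0 °C → rt
Reagents that add atoms: none
Why: Dess–Martin oxidation under pyridine buffering should give the aldehyde without touching the ketal, and the aldehyde has no α-hydrogen, so it can neither epimerise nor self-condense.

Step 6
Reactants: 9 (2S)-2-methyl-2-(2-methyl-1,3-dioxolan-2-yl)pent-4-enal; 10 trimethyl phosphonoacetate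
Product: 11 methyl (2E,4S)-4-methyl-4-(2-methyl-1,3-dioxolan-2-yl)hepta-2,6-dienoate
Conditions: NaH, THF, 0 °C → rt
Reagents that add atoms: none
Why: Horner–Wadsworth–Emmons olefination with a stabilised phosphonate anion should give the E-enoate, and the non-enolisable aldehyde tolerates the basic conditions.

Step 7
Reactants: 11 methyl (2E,4S)-4-methyl-4-(2-methyl-1,3-dioxolan-2-yl)hepta-2,6-dienoate
Product: 12 methyl (2E,4S)-4-methyl-4-(2-methyl-1,3-dioxolan-2-yl)-8-oxooct-2-enoate
Conditions: Rh(acac)(CO)2 (1 mol %), 4,5-bis(diphenylphosphino)-9,9-dimethylxanthene (2 mol %), CO/H2 (1:1, 10 bar), toluene, 70 °C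
Reagents that add atoms: carbon monoxide ([C-]#[O+])
Why: Rhodium-catalysed hydroformylation with a wide-bite-angle diphosphine should place the formyl group on the terminal carbon of the monosubstituted alkene (linear-selective), while the hindered, electron-poor disubstituted enoate reacts far more slowly.

Step 8
Reactants: 12 methyl (2E,4S)-4-methyl-4-(2-methyl-1,3-dioxolan-2-yl)-8-oxooct-2-enoate
Product: 13 methyl 2-[(1R,2R,6S)-2-hydroxy-6-methyl-6-(2-methyl-1,3-dioxolan-2-yl)cyclohexyl]acetate
Conditions: SmI2 (2.5 equiv), MeOH (4 equiv), THF, −78 °C, slow addition of 12 (final 0.01 M)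
Reagents that add atoms: none
Why: SmI2 (divalent samarium) transfers one electron to the C9 aldehyde to give a samarium-bound ketyl radical, which adds to C10, the β-carbon of the E-enoate; a second electron turns the α-ester radical into a samarium enolate that methanol protonates. This is the known reductive ketyl–olefin cyclization of aldehydes onto α,β-unsaturated esters, which gives trans-2-substituted cycloalkanols. Ring B closes in a 6-exo-trig mode through a chair-like transition state. C9 and C10 should come out trans (9α-OH, 10β side chain) because the bulky samarium alkoxide and the enoate both take pseudo-equatorial sites and avoid each other. The sense relative to the existing quaternary C5 should follow from the same chair: the dioxolane-bearing carbon is much larger than methyl and takes the equatorial site, which leaves C14 axial and cis to the new side chain. The step needs the aldehyde to be reduced in preference to the enoate and needs no second carbonyl within reach, which the ketal mask, the absence of HMPA and the high dilution (against pinacol dimerisation) secure.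

Step 9
Reactants: 13 methyl 2-[(1R,2R,6S)-2-hydroxy-6-methyl-6-(2-methyl-1,3-dioxolan-2-yl)cyclohexyl]acetate
Product: 14 methyl 2-[(1R,2R,6S)-6-methyl-6-(2-methyl-1,3-dioxolan-2-yl)-2-(triisopropylsilyloxy)cyclohexyl]acetate
Conditions: i-Pr3SiOSO2CF3, 2,6-lutidine, CH2Cl2, −78 → 0 °C
Reagents that add atoms: triisopropylsilyl trifluoromethanesulfonate (CC(C)[Si](C(C)C)(C(C)C)OS(=O)(=O)C(F)(F)F)
Why: Silylation of the hindered secondary alcohol with a silyl triflate and a hindered base at low temperature should spare the dioxolane, and the triisopropylsilyl ether is chosen because it must survive the acids of steps 10, 12 and 13 and the lithium/ammonia of step 14.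

Step 10
Reactants: 14 methyl 2-[(1R,2R,6S)-6-methyl-6-(2-methyl-1,3-dioxolan-2-yl)-2-(triisopropylsilyloxy)cyclohexyl]acetate
Product: 15 methyl 2-[(1R,2R,6S)-6-acetyl-6-methyl-2-(triisopropylsilyloxy)cyclohexyl]acetate
Conditions: 2 M HCl, THF, rt → 40 °C
Reagents that add atoms: water (O)
Why: Acid hydrolysis of the dioxolane frees the methyl ketone (C4 and C3), while the triisopropylsilyl ether and the methyl ester are stable to dilute aqueous acid.

Step 11
Reactants: 15 methyl 2-[(1R,2R,6S)-6-acetyl-6-methyl-2-(triisopropylsilyloxy)cyclohexyl]acetate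
Product: 16 5β-methyl-9α-(triisopropylsilyloxy)-trans-decalin-2,4-dione
Conditions: KOt-Bu (2.5 equiv), THF, 0 °C → rt; then 1 M HCl to pH 4
Reagents that add atoms: none
Why: Intramolecular Claisen condensation: the ketone can enolise only at its methyl group (C3) because C5 is quaternary, its enolate attacks the ester carbon C2 in a six-membered closure that makes ring A, deprotonation of the 1,3-dione drives the equilibrium, and the trans ring fusion follows from the fixed, non-enolisable C5 and C10.

Step 12
Reactants: 16 5β-methyl-9α-(triisopropylsilyloxy)-trans-decalin-2,4-dione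
Product: 17 2-methoxy-5β-methyl-9α-(triisopropylsilyloxy)-trans-decal-2-en-4-one
Conditions: MeOH, p-toluenesulfonic acid monohydrate (cat.), benzene, 60 °C, 4 Å molecular sieves
Reagents that add atoms: methanol (CO)
Why: Acid-catalysed enol etherification of the 1,3-dione under equilibrating conditions should place the methoxy group on the unhindered C2 oxygen and leave the carbonyl at C4 beside the quaternary C5, as is usual for 4,4-disubstituted cyclohexane-1,3-diones.

Step 13
Reactants: 17 2-methoxy-5β-methyl-9α-(triisopropylsilyloxy)-trans-decal-2-en-4-one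
Product: 19 4,5β-dimethyl-9α-(triisopropylsilyloxy)-trans-decal-3-en-2-one, via tertiary carbinol 18 (not isolated)
Conditions: MeLi, THF, −78 → 0 °C; then 1 M HCl, THF, rt
Reagents that add atoms: methyllithium ([Li]C); water (O)
Why: Stork–Danheiser transposition: methyllithium adds 1,2 to the vinylogous ester carbonyl C4 (which has no α′-hydrogen to lose), and acid hydrolysis of the enol ether with loss of the C4 hydroxyl should give the 4-methyl-3-en-2-one, C15 now being in place.

Step 14
Reactants: 19 4,5β-dimethyl-9α-(triisopropylsilyloxy)-trans-decal-3-en-2-one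
Product: 20 4β,5β-dimethyl-9α-(triisopropylsilyloxy)-trans-decalin-2-one
Conditions: Li, NH3 (l), THF, t-BuOH (1 equiv), −78 °C; then NH4Cl
Reagents that add atoms: none
Why: Dissolving-metal reduction of the enone: the β-carbanion at C4 should be protonated axially from the α face, anti to the axial C14 methyl, so that C15 becomes equatorial (β) and cis to C14, and the silyl ether is inert.

Step 15
Reactants: 20 4β,5β-dimethyl-9α-(triisopropylsilyloxy)-trans-decalin-2-one
Product: 21 4β,5β-dimethyl-9α-(triisopropylsilyloxy)-trans-decalin-2α-ol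
Conditions: LiBH(s-Bu)3, THF, −78 °C; then NaOH, H2O2
Reagents that add atoms: none
Why: The bulky trialkylborohydride should attack the C2 ketone along the equatorial trajectory (from the β side) and so give the axial 2α-alcohol.

Step 16
Reactants: 21 4β,5β-dimethyl-9α-(triisopropylsilyloxy)-trans-decalin-2α-ol
Product: 22 2α-acetoxy-4β,5β-dimethyl-9α-(triisopropylsilyloxy)-trans-decalin
Conditions: Ac2O, 4-(dimethylamino)pyridine (cat.), pyridine, rt
Reagents that add atoms: acetic anhydride (CC(=O)OC(C)=O)
Why: Nucleophile-catalysed acylation of the only free hydroxyl installs the C2 acetate of the target with retention.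

Step 17
Reactants: 22 2α-acetoxy-4β,5β-dimethyl-9α-(triisopropylsilyloxy)-trans-decalin
Product: 23 2α-acetoxy-4β,5β-dimethyl-trans-decalin-9α-ol
Conditions: HF·pyridine, THF/pyridine, rt → 40 °C
Reagents that add atoms: none
Why: Fluoride cleavage of the Si–O bond under buffered acidic conditions should free the C9 hydroxyl without hydrolysing or moving the acetate.

Step 18
Reactants: 23 2α-acetoxy-4β,5β-dimethyl-trans-decalin-9α-ol
Product: 24 2α-acetoxy-4β,5β-dimethyl-trans-decalin-9-one
Conditions: Dess–Martin periodinane, pyridine, CH2Cl2, rt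
Reagents that add atoms: none
Why: Dess–Martin oxidation under near-neutral conditions gives the C9 ketone without epimerising C10 or touching the acetate.

Step 19
Reactants: 24 2α-acetoxy-4β,5β-dimethyl-trans-decalin-9-one
Product: 25 2α-acetoxy-4β,5β-dimethyl-9-(trimethylsilyloxy)-trans-decal-8-ene
Conditions: LiN(i-Pr)2 (1.1 equiv), Me3SiCl (premixed, in situ quench), THF, −78 °C; Et3N, cold aq. NaHCO3
Reagents that add atoms: chlorotrimethylsilane (C[Si](C)(C)Cl)
Why: Kinetic deprotonation with a hindered amide base should occur at the less substituted C8 methylene rather than at the ring-fusion C10, the enolate is silylated as it forms, and any acetate enolate is trapped as a ketene silyl acetal that reverts to the acetate on work-up.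

Step 20
Reactants: 25 2α-acetoxy-4β,5β-dimethyl-9-(trimethylsilyloxy)-trans-decal-8-ene
Product: 26 2α-acetoxy-4β,5β-dimethyl-trans-decal-7-en-9-one
Conditions: Pd(OAc)2 (1.1 equiv), MeCN, rt
Reagents that add atoms: none
Why: Saegusa–Ito oxidation: palladation of the silyl enol ether at C8 and β-hydride elimination from C7 should give the 7-en-9-one regiospecifically under neutral conditions that leave C10 and the acetate alone.

Step 21
Reactants: 26 2α-acetoxy-4β,5β-dimethyl-trans-decal-7-en-9-one
Product: 27 2α-acetoxy-4β,5β-dimethyl-trans-decal-7-en-9α-ol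
Conditions: (3aS)-1-methyl-3,3-diphenyltetrahydro-1H,3H-pyrrolo[1,2-c][1,3,2]oxazaborole (0.5 equiv), BH3·SMe2, THF, −40 °C; MeOH
Reagents that add atoms: none
Why: Corey–Bakshi–Shibata reduction: the oxazaborolidine–borane complex binds the carbonyl oxygen on the side of the small vinylic C8 flank and transfers hydride in a 1,2-manner to the β face of C9, so the pseudo-equatorial 9α-alcohol should form by catalyst control against the modest bias of the axial C14 methyl, and the acetate is not reduced at this temperature.

Step 22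
Reactants: 27 2α-acetoxy-4β,5β-dimethyl-trans-decal-7-en-9α-ol
Product: 28 2α-acetoxy-7α,8α-epoxy-4β,5β-dimethyl-trans-decalin-9α-ol
Conditions: VO(acac)2 (5 mol %), t-BuOOH (decane), CH2Cl2, 0 °C → rt
Reagents that add atoms: tert-butyl hydroperoxide (CC(C)(C)OO)
Why: Hydroxyl-directed vanadium-catalysed epoxidation delivers oxygen syn to the 9α-hydroxyl, that is to the α face of C7=C8, which is also the face away from the axial C14 methyl, so both effects should give the 7α,8α-epoxide.

Step 23
Reactants: 28 2α-acetoxy-7α,8α-epoxy-4β,5β-dimethyl-trans-decalin-9α-ol; 29 2-bromopropene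
Product: 30 2α-acetoxy-7β-isopropenyl-4β,5β-dimethyl-trans-decalin-8α,9α-diol
Conditions: 29, t-BuLi (2 equiv per bromide), Et2O, −78 °C; CuI, −40 °C; then 28 (cuprate in fourfold excess), Et2O, −40 → 0 °C; aq. NH4Cl/NH3
Reagents that add atoms: none
Why: SN2 opening of the epoxide by lithium diisopropenylcuprate: trans-diaxial (Fürst–Plattner) opening should bring the carbon nucleophile to C7 from the β face with inversion and leave the axial 8α-hydroxyl, attack at C8 being disfavoured by the twist-boat it requires and by the neighbouring alkoxide, and the acetate should survive the soft cuprate at low temperature.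

Step 24
Reactants: 30 2α-acetoxy-7β-isopropenyl-4β,5β-dimethyl-trans-decalin-8α,9α-diol; 31 angelic acid
Product: 32 target CNP0217919.1 (2α-acetoxy-9α-[(2Z)-2-methylbut-2-enoyloxy]-7β-isopropenyl-4β,5β-dimethyl-trans-decalin-8α-ol)
Conditions: 31, 2,4,6-trichlorobenzoyl chloride, Et3N, toluene, rt; then 30, toluene, 75 °C (no nucleophilic amine catalyst)
Reagents that add atoms: none
Why: Yamaguchi-type mixed-anhydride esterification run without a nucleophilic catalyst should keep the Z geometry of the angelate, and the equatorial 9α-hydroxyl of the cis-diol should be acylated in preference to the axial 8α-hydroxyl, which is flanked by the axial isopropenyl group.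

**Compound list**

1 | ethyl 2-methyl-3-oxobutanoate | CCOC(=O)C(C)C(C)=O | starting material
2 | D-valine tert-butyl ester | CC(C)[C@@H](N)C(=O)OC(C)(C)C | starting material
3 | ethyl (2Z)-3-{[(2R)-1-tert-butoxy-3-methyl-1-oxobutan-2-yl]amino}-2-methylbut-2-enoate | CCOC(=O)/C(C)=C(/C)N[C@H](C(C)C)C(=O)OC(C)(C)C | intermediate
4 | allyl bromide | C=CCBr | starting material
5 | allylated ketimine, ethyl (2R)-2-{N-[(2R)-1-tert-butoxy-3-methyl-1-oxobutan-2-yl]ethanimidoyl}-2-methylpent-4-enoate | C=CC[C@](C)(C(C)=N[C@H](C(C)C)C(=O)OC(C)(C)C)C(=O)OCC | intermediate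
6 | ethyl (2R)-2-acetyl-2-methylpent-4-enoate | C=CC[C@](C)(C(C)=O)C(=O)OCC | intermediate
7 | ethyl (2R)-2-methyl-2-(2-methyl-1,3-dioxolan-2-yl)pent-4-enoate | C=CC[C@](C)(C1(C)OCCO1)C(=O)OCC | intermediate
8 | (2S)-2-methyl-2-(2-methyl-1,3-dioxolan-2-yl)pent-4-en-1-ol | C=CC[C@](C)(C1(C)OCCO1)CO | intermediate
9 | (2S)-2-methyl-2-(2-methyl-1,3-dioxolan-2-yl)pent-4-enal | C=CC[C@](C)(C1(C)OCCO1)C=O | intermediate
10 | trimethyl phosphonoacetate | COC(=O)CP(=O)(OC)OC | starting material
11 | methyl (2E,4S)-4-methyl-4-(2-methyl-1,3-dioxolan-2-yl)hepta-2,6-dienoate | C=CC[C@](C)(C1(C)OCCO1)/C=C/C(=O)OC | intermediate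
12 | methyl (2E,4S)-4-methyl-4-(2-methyl-1,3-dioxolan-2-yl)-8-oxooct-2-enoate | O=CCCC[C@](C)(C1(C)OCCO1)/C=C/C(=O)OC | intermediate
13 | methyl 2-[(1R,2R,6S)-2-hydroxy-6-methyl-6-(2-methyl-1,3-dioxolan-2-yl)cyclohexyl]acetate | C1C[C@](C)(C2(C)OCCO2)[C@@H](CC(=O)OC)[C@H](O)C1 | intermediate
14 | methyl 2-[(1R,2R,6S)-6-methyl-6-(2-methyl-1,3-dioxolan-2-yl)-2-(triisopropylsilyloxy)cyclohexyl]acetate | C1C[C@](C)(C2(C)OCCO2)[C@@H](CC(=O)OC)[C@H](O[Si](C(C)C)(C(C)C)C(C)C)C1 | intermediate
15 | methyl 2-[(1R,2R,6S)-6-acetyl-6-methyl-2-(triisopropylsilyloxy)cyclohexyl]acetate | C1C[C@](C)(C(C)=O)[C@@H](CC(=O)OC)[C@H](O[Si](C(C)C)(C(C)C)C(C)C)C1 | intermediate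
16 | 5β-methyl-9α-(triisopropylsilyloxy)-trans-decalin-2,4-dione | C1C[C@]2(C)C(=O)CC(=O)C[C@H]2[C@H](O[Si](C(C)C)(C(C)C)C(C)C)C1 | intermediate
17 | 2-methoxy-5β-methyl-9α-(triisopropylsilyloxy)-trans-decal-2-en-4-one | C1C[C@]2(C)C(=O)C=C(OC)C[C@H]2[C@H](O[Si](C(C)C)(C(C)C)C(C)C)C1 | intermediate
18 | tertiary carbinol, 2-methoxy-4,5β-dimethyl-9α-(triisopropylsilyloxy)-trans-decal-2-en-4-ol (C4 epimers) | C1C[C@]2(C)C(C)(O)C=C(OC)C[C@H]2[C@H](O[Si](C(C)C)(C(C)C)C(C)C)C1 | intermediate
19 | 4,5β-dimethyl-9α-(triisopropylsilyloxy)-trans-decal-3-en-2-one | C1C[C@]2(C)C(C)=CC(=O)C[C@H]2[C@H](O[Si](C(C)C)(C(C)C)C(C)C)C1 | intermediate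
20 | 4β,5β-dimethyl-9α-(triisopropylsilyloxy)-trans-decalin-2-one | C1C[C@]2(C)[C@@H](C)CC(=O)C[C@H]2[C@H](O[Si](C(C)C)(C(C)C)C(C)C)C1 | intermediate
21 | 4β,5β-dimethyl-9α-(triisopropylsilyloxy)-trans-decalin-2α-ol | C1C[C@]2(C)[C@@H](C)C[C@H](O)C[C@H]2[C@H](O[Si](C(C)C)(C(C)C)C(C)C)C1 | intermediate
22 | 2α-acetoxy-4β,5β-dimethyl-9α-(triisopropylsilyloxy)-trans-decalin | C1C[C@]2(C)[C@@H](C)C[C@H](OC(C)=O)C[C@H]2[C@H](O[Si](C(C)C)(C(C)C)C(C)C)C1 | intermediate
23 | 2α-acetoxy-4β,5β-dimethyl-trans-decalin-9α-ol | C1C[C@]2(C)[C@@H](C)C[C@H](OC(C)=O)C[C@H]2[C@H](O)C1 | intermediate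
24 | 2α-acetoxy-4β,5β-dimethyl-trans-decalin-9-one | C1C[C@]2(C)[C@@H](C)C[C@H](OC(C)=O)C[C@H]2C(=O)C1 | intermediate
25 | 2α-acetoxy-4β,5β-dimethyl-9-(trimethylsilyloxy)-trans-decal-8-ene | C1C[C@]2(C)[C@@H](C)C[C@H](OC(C)=O)C[C@H]2C(O[Si](C)(C)C)=C1 | intermediate
26 | 2α-acetoxy-4β,5β-dimethyl-trans-decal-7-en-9-one | O=C1C=CC[C@]2(C)[C@@H](C)C[C@H](OC(C)=O)C[C@@H]12 | intermediate
27 | 2α-acetoxy-4β,5β-dimethyl-trans-decal-7-en-9α-ol | O[C@@H]1C=CC[C@]2(C)[C@@H](C)C[C@H](OC(C)=O)C[C@@H]12 | intermediate
28 | 2α-acetoxy-7α,8α-epoxy-4β,5β-dimethyl-trans-decalin-9α-ol | [C@@H]13C[C@]2(C)[C@@H](C)C[C@H](OC(C)=O)C[C@H]2[C@H](O)[C@@H]1O3 | intermediate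
29 | 2-bromopropene | C=C(C)Br | starting material
30 | 2α-acetoxy-7β-isopropenyl-4β,5β-dimethyl-trans-decalin-8α,9α-diol | C=C(C)[C@H]1C[C@]2(C)[C@@H](C)C[C@H](OC(C)=O)C[C@H]2[C@H](O)[C@@H]1O | intermediate
31 | angelic acid, (2Z)-2-methylbut-2-enoic acid | C/C=C(/C)C(=O)O | starting material
32 | CNP0217919.1, 2α-acetoxy-9α-[(2Z)-2-methylbut-2-enoyloxy]-7β-isopropenyl-4β,5β-dimethyl-trans-decalin-8α-ol | C=C(C)[C@H]1C[C@]2(C)[C@@H](C)C[C@H](OC(C)=O)C[C@H]2[C@H](OC(=O)/C(C)=C\C)[C@@H]1O | target

**Step count and risks**

Total step count: 24. Longest linear sequence: 24 steps (1 → 32).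

Steps most likely to fail:

Step 21. Hydride may be delivered to the α face instead, because the axial C14 methyl screens the β face of the C9 carbonyl and works against the catalyst; the facial selectivity may then be poor.

Step 23. The axial approach to C7 runs syn to the axial C14 methyl, so the opening may be slow or may shift to C8, and long exposure to the organometallic reagent may cleave the C2 acetate. The fallback sets out from epoxy alcohol 28 and comes back at diol 30; it replaces the cuprate by a Lewis-acidic alkynylalane with a slim, linear carbon nucleophile. Et2AlC≡CSiMe3 (from Me3SiC≡CLi and Et2AlCl) in toluene at 0 °C → rt should open the epoxide trans-diaxially at C7 and leave esters alone, giving 2α-acetoxy-4β,5β-dimethyl-7β-[(trimethylsilyl)ethynyl]-trans-decalin-8α,9α-diol F1. Bu4NF buffered with acetic acid (THF, 0 °C) should give 2α-acetoxy-7β-ethynyl-4β,5β-dimethyl-trans-decalin-8α,9α-diol F2. Zirconium-catalysed methylalumination of the terminal alkyne (Me3Al, (C5H5)2ZrCl2, CH2Cl2, −20 °C → rt; then water; Negishi carboalumination) should put the methyl group on the internal alkyne carbon and, after protonolysis, give the isopropenyl diol 30.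

Step 8. Induction from the quaternary C5 may be weak in the ring closure, so that the methyl and the dioxolane-bearing carbon exchange the axial and equatorial sites, and pinacol dimerisation or plain reduction of the aldehyde may compete. The fallback sets out from aldehyde enoate 12 and comes back at hydroxy ester 13; it makes the C9–C10 bond with an acyl radical instead of a ketyl. tert-Dodecanethiol (cat.) and azobisisobutyronitrile in chlorobenzene at 80 °C (thiol-catalysed radical hydroacylation, 6-exo) should give methyl 2-[(1R,6S)-6-methyl-6-(2-methyl-1,3-dioxolan-2-yl)-2-oxocyclohexyl]acetate F3. In this ketone C10 is α to the carbonyl and can be equilibrated with 1,8-diazabicyclo[5.4.0]undec-7-ene to the isomer that carries the side chain equatorial. Electron-transfer reduction of the ketone (SmI2, THF/H2O, 0 °C), which should give the more stable equatorial alcohol, then leads back to 13.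

**Further compounds**

F1 | step 23 | 2α-acetoxy-4β,5β-dimethyl-7β-[(trimethylsilyl)ethynyl]-trans-decalin-8α,9α-diol | C[Si](C)(C)C#C[C@H]1C[C@]2(C)[C@@H](C)C[C@H](OC(C)=O)C[C@H]2[C@H](O)[C@@H]1O
F2 | step 23 | 2α-acetoxy-7β-ethynyl-4β,5β-dimethyl-trans-decalin-8α,9α-diol | C#C[C@H]1C[C@]2(C)[C@@H](C)C[C@H](OC(C)=O)C[C@H]2[C@H](O)[C@@H]1O
F3 | step 8 | methyl 2-[(1R,6S)-6-methyl-6-(2-methyl-1,3-dioxolan-2-yl)-2-oxocyclohexyl]acetate | C1C[C@](C)(C2(C)OCCO2)[C@@H](CC(=O)OC)C(=O)C1
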